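**Retrosynthetic overview**

1. Enabling feature (drimane numbering: ring A = C1–C5/C10, ring B = C5–C10, C11 = benzylic CH2): ring B carries its methyl groups on C8 and C10, both flanking C9, with C6 para to C9. With C6 and C9 raised to carbonyls it is 2,6-dimethyl-1,4-benzoquinone (1), the ring-fusion bond C5–C10 is one of its C=C bonds, and C1–C2–C3–C4(CH3)2 of ring A is 4-methylpenta-1,3-diene (2).
2. Key disconnection: C1–C10 and C4–C5 together, by a catalytic enantioselective Diels–Alder reaction of 2 with 1; this closes ring A on the purchased ring B and sets the quaternary C10.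
3. The two helper carbonyls are then spent: C6=O → enol triflate → C–H gives a linear dienone, whose Li/NH3 1,6-reduction installs the trans ring fusion (C5–H); C9=O → exocyclic methylene (drima-7,9(11)-diene).
4. Last disconnection C11–aryl: 9-BBN hydroboration of the diene (sets C9) and B-alkyl Suzuki–Miyaura coupling with MOM-protected methyl 5-bromo-2,3,4-trihydroxybenzoate; MOM removal ends the route.
5. Ring order: ring B (commercial quinone) → ring A (key step) → arene joined last.

Key step: step 1

Assumption: the (R)-diphenylprolinol-derived oxazaborolidinium ion is taken to expose the quinone face that leads to the (8aS) adduct (α-C–H···O binding model for quinones); if the opposite sense is found, the mirror-image catalyst is used and nothing else changes.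

**Route**

Step 1
Reactants: 1 2,6-dimethyl-1,4-benzoquinone; 2 4-methylpenta-1,3-diene
Product: 3 (4aR,8aS)-2,5,5,8a-tetramethyl-4a,5,8,8a-tetrahydronaphthalene-1,4-dione (cis-fused adduct)
Conditions: (R)-α,α-diphenylprolinol-derived B-(o-tolyl)oxazaborolidine (20 mol %), Tf2NH (18 mol %), 2 (4 equiv), CH2Cl2, −78 → −40 °C
Reagents that add atoms: none
Why: The cationic oxazaborolidinium binds the carbonyl of 1 that sits between the two ring C–H groups (less hindered, more basic), which makes the methyl-bearing β-carbon the electrophilic terminus; a concerted but asynchronous [4+2] cycloaddition follows in which the CH2 terminus of 2 bonds first to that carbon (C1–C10) and the C(CH3)2 terminus closes onto the neighbouring CH (C4–C5). The closest known reaction type is the chiral oxazaborolidinium-catalysed Diels–Alder reaction of alkyl-1,4-benzoquinones with acyclic dienes, together with the Lewis-acid-controlled regiochemistry of 2,6-dimethylbenzoquinone. Ring A is closed by intermolecular [4+2] cycloaddition onto the preformed ring B, suprafacial on both partners, hence the cis fusion at this stage. The quaternary C10 (8aS) is set by the catalyst, whose aryl group shields one face of the bound quinone; C5 is set cis to the angular methyl by the suprafacial addition and is provisional (made planar in step 2, reset in step 4). The step needs regio- and enantioface selectivity: the first comes from the Lewis acid position matched with the polarisation of the diene (tertiary allyl-cation character at C(CH3)2), the second from the catalyst, while the two C=C bonds of 1 are equivalent by symmetry and the diene termini carry no stereogenic substituent, so site and endo/exo selectivity do not arise. The diene is used in excess at low temperature because its Z-methyl group slows s-cis alignment and invites acid-induced oligomerisation.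

Step 2
Reactants: 3 (4aR,8aS)-2,5,5,8a-tetramethyl-4a,5,8,8a-tetrahydronaphthalene-1,4-dione
Product: 5 (8aS)-2,5,5,8a-tetramethyl-1-oxo-1,5,8,8a-tetrahydronaphthalen-4-yl trifluoromethanesulfonate, via lithium enolate 4 (not isolated)
Conditions: LiN(i-Pr)2 (1.1 equiv), THF, −78 °C; then N-(5-chloropyridin-2-yl)bis(trifluoromethanesulfonimide) (1.2 equiv), −78 → 0 °C
Reagents that add atoms: N-(5-chloropyridin-2-yl)bis(trifluoromethanesulfonimide), O=S(=O)(N(c1ccc(Cl)cn1)S(=O)(=O)C(F)(F)F)C(F)(F)F
Why: Kinetic α'-deprotonation of the only α-hydrogen (ring-fusion C5–H next to the C6 carbonyl; the C9 carbonyl has none) and O-triflation of the cross-conjugated enolate is standard enol triflate formation, and it turns the provisional C5 stereocentre into an sp2 carbon.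

Step 3
Reactants: 5 (8aS)-2,5,5,8a-tetramethyl-1-oxo-1,5,8,8a-tetrahydronaphthalen-4-yl trifluoromethanesulfonate
Product: 6 (8aS)-2,5,5,8a-tetramethyl-5,8-dihydronaphthalen-1(8aH)-one
Conditions: Pd(OAc)2 (5 mol %), PPh3 (10 mol %), HCO2H (2 equiv), Et3N (3 equiv), DMF, 60 °C, dark
Reagents that add atoms: none
Why: Palladium-catalysed formate reduction of an enol triflate (oxidative addition to zerovalent palladium, formate exchange, loss of CO2, C–H reductive elimination) replaces C6–OTf by C6–H without touching the enone; the resulting 2,4-dienone cannot aromatise because C10 is quaternary and is shielded from dimerisation by its fully substituted terminus.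

Step 4
Reactants: 6 (8aS)-2,5,5,8a-tetramethyl-5,8-dihydronaphthalen-1(8aH)-one
Product: 9 (4aS,8aS)-2,5,5,8a-tetramethyl-4a,5,8,8a-tetrahydronaphthalen-1(4H)-one, via lithium dienolate 7 (not isolated), via deconjugated enone 8 (not isolated)
Conditions: Li (2.5 equiv), t-BuOH (1 equiv), NH3(l)/THF, −78 °C; isoprene, then NH4Cl; then DBU (0.2 equiv), CH2Cl2, rt
Reagents that add atoms: none
Why: Dissolving-metal 1,6-reduction of a linearly conjugated dienone protonates the δ-carbon (C5) axially on the α-face, away from the angular C10 methyl and the 4β-methyl, which should give the trans fusion (4aS) by the same control as in Birch-type reductions of octalones; the surviving lithium dienolate is quenched to the β,γ-enone, DBU moves the double bond into conjugation, and the isolated ring A alkene is inert.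

Step 5
Reactants: 9 (4aS,8aS)-2,5,5,8a-tetramethyl-4a,5,8,8a-tetrahydronaphthalen-1(4H)-one
Product: 10 (4aS,8aS)-2,5,5,8a-tetramethyl-4a,5,6,7,8,8a-hexahydronaphthalen-1(4H)-one (11-nordrim-7-en-9-one)
Conditions: H2 (1 atm), RhCl(PPh3)3 (5 mol %), benzene/EtOH, rt
Reagents that add atoms: none
Why: Homogeneous hydrogenation with RhCl(PPh3)3 reduces the cis-disubstituted ring A alkene much faster than the trisubstituted α-methyl enone, so only ring A is saturated and no stereocentre is formed.

Step 6
Reactants: 10 (4aS,8aS)-2,5,5,8a-tetramethyl-4a,5,6,7,8,8a-hexahydronaphthalen-1(4H)-one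
Product: 11 (4aS,8aS)-4,4,7,8a-tetramethyl-8-methylidene-1,2,3,4,4a,5,8,8a-octahydronaphthalene (drima-7,9(11)-diene)
Conditions: Ph3PCH3Br (3 equiv), KOtBu (2.8 equiv), toluene, 90 °C
Reagents that add atoms: methyltriphenylphosphonium bromide, C[P+](c1ccccc1)(c1ccccc1)c1ccccc1.[Br-]
Why: Wittig methylenation with excess ylide in hot toluene is the standard answer to hindered ketones; the ketone has no α-hydrogen to epimerise, and any dienolate formed by γ-deprotonation returns 10 on work-up.

Step 7
Reactants: 12 methyl 2,3,4-trihydroxybenzoate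
Product: 13 methyl 2,3,4-tris(methoxymethoxy)benzoate
Conditions: NaH (3.6 equiv), MOMCl (3.6 equiv), DMF, 0 °C → rt, Ar
Reagents that add atoms: chloromethyl methyl ether, COCCl
Why: Williamson-type O-alkylation of the three phenoxides; NaH is chosen so that the hydrogen-bonded 2-OH next to the ester also reacts.

Step 8
Reactants: 13 methyl 2,3,4-tris(methoxymethoxy)benzoate
Product: 14 methyl 5-bromo-2,3,4-tris(methoxymethoxy)benzoate
Conditions: NBS (1.05 equiv), MeCN, 0 °C → rt
Reagents that add atoms: N-bromosuccinimide, O=C1CCC(=O)N1Br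
Why: Electrophilic aromatic bromination should go to C5, the only free position ortho/para to two alkoxy groups and meta to the ester (C6 is ortho to the ester and activated only by the twisted central alkoxy group).

Step 9
Reactants: 11 drima-7,9(11)-diene; 14 methyl 5-bromo-2,3,4-tris(methoxymethoxy)benzoate
Product: 16 methyl 2,3,4-tris(methoxymethoxy)-5-{[(1S,4aS,8aS)-2,5,5,8a-tetramethyl-1,4,4a,5,6,7,8,8a-octahydronaphthalen-1-yl]methyl}benzoate, via B-(drim-7-en-11-yl)-9-BBN 15 (not isolated)
Conditions: 9-BBN (1.3 equiv), THF, 0 → 50 °C; then 14 (0.9 equiv), Pd(dppf)Cl2 (5 mol %), K3PO4 (3 equiv, 3 M aq.), DMF, 60 °C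
Reagents that add atoms: none
Why: 9-BBN adds to the exocyclic 1,1-disubstituted double bond of the diene with boron on C11 and hydrogen delivered to C9 from the α-face, anti to the axial C10 methyl, which sets C9 (S) with the CH2 group equatorial; the B-alkyl Suzuki–Miyaura coupling then joins the primary alkylborane to 14 and tolerates the ester and the MOM ethers.

Step 10
Reactants: 16 methyl 2,3,4-tris(methoxymethoxy)-5-{[(1S,4aS,8aS)-2,5,5,8a-tetramethyl-1,4,4a,5,6,7,8,8a-octahydronaphthalen-1-yl]methyl}benzoate
Product: 17 methyl 2,3,4-trihydroxy-5-{[(1S,4aS,8aS)-2,5,5,8a-tetramethyl-1,4,4a,5,6,7,8,8a-octahydronaphthalen-1-yl]methyl}benzoate (CNP0185238.1)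
Conditions: HCl (ca. 1 M in MeOH), MeOH, 0 °C → rt
Reagents that add atoms: none
Why: Acid-catalysed transacetalisation transfers the three MOM groups to methanol; methanol keeps the methyl ester unchanged, and dilute acid at room temperature should not protonate the trisubstituted alkene (which would cause migration or chroman formation).

**Compound list**

1 | 2,6-dimethyl-1,4-benzoquinone | CC1=CC(=O)C=C(C)C1=O | starting material
2 | 4-methylpenta-1,3-diene | C=CC=C(C)C | starting material
3 | (4aR,8aS)-2,5,5,8a-tetramethyl-4a,5,8,8a-tetrahydronaphthalene-1,4-dione | CC1=CC(=O)[C@@H]2C(C)(C)C=CC[C@]2(C)C1=O | intermediate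
4 | lithium (8aS)-2,5,5,8a-tetramethyl-1-oxo-1,5,8,8a-tetrahydronaphthalen-4-olate (lithium enolate of 3, not isolated) | [Li+].CC1=CC([O-])=C2C(C)(C)C=CC[C@]2(C)C1=O | intermediate
5 | (8aS)-2,5,5,8a-tetramethyl-1-oxo-1,5,8,8a-tetrahydronaphthalen-4-yl trifluoromethanesulfonate | CC1=CC(OS(=O)(=O)C(F)(F)F)=C2C(C)(C)C=CC[C@]2(C)C1=O | intermediate
6 | (8aS)-2,5,5,8a-tetramethyl-5,8-dihydronaphthalen-1(8aH)-one | CC1=CC=C2C(C)(C)C=CC[C@]2(C)C1=O | intermediate
7 | lithium (4aS,8aS)-2,5,5,8a-tetramethyl-4a,5,8,8a-tetrahydronaphthalen-1-olate (lithium dienolate, not isolated) | [Li+].[O-]C1=C(C)C=C[C@H]2C(C)(C)C=CC[C@]12C | intermediate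
8 | (4aS,8aS)-2,5,5,8a-tetramethyl-4a,5,8,8a-tetrahydronaphthalen-1(2H)-one (C2 epimers, not isolated) | CC1C=C[C@H]2C(C)(C)C=CC[C@]2(C)C1=O | intermediate
9 | (4aS,8aS)-2,5,5,8a-tetramethyl-4a,5,8,8a-tetrahydronaphthalen-1(4H)-one | CC1=CC[C@H]2C(C)(C)C=CC[C@]2(C)C1=O | intermediate
10 | (4aS,8aS)-2,5,5,8a-tetramethyl-4a,5,6,7,8,8a-hexahydronaphthalen-1(4H)-one (11-nordrim-7-en-9-one) | CC1=CC[C@H]2C(C)(C)CCC[C@]2(C)C1=O | intermediate
11 | (4aS,8aS)-4,4,7,8a-tetramethyl-8-methylidene-1,2,3,4,4a,5,8,8a-octahydronaphthalene (drima-7,9(11)-diene) | C=C1C(C)=CC[C@H]2C(C)(C)CCC[C@]12C | intermediate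
12 | methyl 2,3,4-trihydroxybenzoate | COC(=O)c1ccc(O)c(O)c1O | starting material
13 | methyl 2,3,4-tris(methoxymethoxy)benzoate | COCOc1ccc(C(=O)OC)c(OCOC)c1OCOC | intermediate
14 | methyl 5-bromo-2,3,4-tris(methoxymethoxy)benzoate | COCOc1c(Br)cc(C(=O)OC)c(OCOC)c1OCOC | intermediate
15 | 9-{[(1S,4aS,8aR)-2,5,5,8a-tetramethyl-1,4,4a,5,6,7,8,8a-octahydronaphthalen-1-yl]methyl}-9-borabicyclo[3.3.1]nonane (not isolated) | CC1=CC[C@H]2C(C)(C)CCC[C@]2(C)[C@H]1CB1C2CCCC1CCC2 | intermediate
16 | methyl 2,3,4-tris(methoxymethoxy)-5-{[(1S,4aS,8aS)-2,5,5,8a-tetramethyl-1,4,4a,5,6,7,8,8a-octahydronaphthalen-1-yl]methyl}benzoate | COC(=O)c1cc(C[C@H]2C(C)=CC[C@H]3C(C)(C)CCC[C@]23C)c(OCOC)c(OCOC)c1OCOC | intermediate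
17 | methyl 2,3,4-trihydroxy-5-{[(1S,4aS,8aS)-2,5,5,8a-tetramethyl-1,4,4a,5,6,7,8,8a-octahydronaphthalen-1-yl]methyl}benzoate | COC(=O)c1cc(C[C@H]2C(C)=CC[C@H]3C(C)(C)CCC[C@]23C)c(O)c(O)c1O | target

**Count and risks**

Total steps: 10. Longest linear sequence: 8 steps (steps 1–6, 9, 10); steps 7–8 make the arene partner.

Steps most likely to fail:

Step 1. The cycloaddition may be too slow because the Z-methyl group of 2 disfavours the s-cis conformer, acid-induced oligomerisation of the diene may compete, or enantioface discrimination may be weak. Fallback, from 1 back to 10: the diene is replaced by allylidenecyclopropane F1 (Wittig reaction of cyclopropylidenetriphenylphosphorane with acrolein), a strain-activated surrogate of 2 with no methyl group on its terminus; the same catalyst should give spiro adduct F2. Exhaustive hydrogenation (H2, PtO2, AcOH; CrO3/H2SO4 to return any carbinol to the ketone) saturates both C=C bonds and opens the cyclopropane at its CH2–CH2 bond to the gem-dimethyl group, giving saturated dione F3. SeO2 (t-BuOH, reflux) dehydrogenates the 1,4-dione to ene-dione F4. Enolisation and triflation as in step 2 (lithium enolate F5, triflate F6), formate reduction as in step 3 (dienone F7), and Li/NH3 reduction with DBU isomerisation as in step 4 (lithium dienolate F8, deconjugated enone F9) then give 10 directly, so step 5 is not needed.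

Step 2. Deprotonation may occur at the γ-methyl group instead of the hindered ring-fusion C–H, or the base may decompose the ene-dione. Fallback, from 3 back to 6: NaBH4/CeCl3·7H2O (MeOH, −78 °C) should reduce only the less hindered C6 carbonyl to γ-hydroxy enone F10 (either C6 epimer serves). Dehydration with methyl N-(triethylammoniosulfonyl)carbamate (benzene, 50 °C), which can only remove the ring-fusion hydrogen, then gives trienone 6 without any enolate chemistry.

Step 4. The dienyl anion may be protonated on the β-face (cis fusion) or at the β- instead of the δ-carbon, or over-reduction may occur. Fallback, from 6 back to 10: all three C=C bonds of 6 are hydrogenated (H2 4 atm, PtO2, AcOH; CrO3·pyridine to re-oxidise any carbinol); hydrogen should add to the hindered 5,6-bond from the α-face, away from the angular methyl, to give trans-fused saturated ketone F11 (C8 epimers). LiN(i-Pr)2 can enolise only toward C8 (lithium enolate F12), TMSCl gives silyl enol ether F13, and Saegusa–Ito oxidation (Pd(OAc)2, MeCN) restores the 7,8-double bond to give 10; step 5 is then not needed.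

Further compounds
F1 | step 1 | allylidenecyclopropane (prop-2-en-1-ylidenecyclopropane) | C=CC=C1CC1
F2 | step 1 | (4a'R,8a'S)-2',8a'-dimethyl-4a',8a'-dihydro-8'H-spiro[cyclopropane-1,5'-naphthalene]-1',4'-dione | CC1=CC(=O)[C@@H]2C3(CC3)C=CC[C@]2(C)C1=O
F3 | step 1 | (8aS)-2,5,5,8a-tetramethyloctahydronaphthalene-1,4-dione (C2 and C4a epimers) | CC1CC(=O)C2C(C)(C)CCC[C@]2(C)C1=O
F4 | step 1 | (8aS)-2,5,5,8a-tetramethyl-4a,5,6,7,8,8a-hexahydronaphthalene-1,4-dione (C4a epimers) | CC1=CC(=O)C2C(C)(C)CCC[C@]2(C)C1=O
F5 | step 1 | lithium (8aS)-2,5,5,8a-tetramethyl-1-oxo-1,5,6,7,8,8a-hexahydronaphthalen-4-olate | [Li+].CC1=CC([O-])=C2C(C)(C)CCC[C@]2(C)C1=O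
F6 | step 1 | (8aS)-2,5,5,8a-tetramethyl-1-oxo-1,5,6,7,8,8a-hexahydronaphthalen-4-yl trifluoromethanesulfonate | CC1=CC(OS(=O)(=O)C(F)(F)F)=C2C(C)(C)CCC[C@]2(C)C1=O
F7 | step 1 | (8aS)-2,5,5,8a-tetramethyl-5,6,7,8-tetrahydronaphthalen-1(8aH)-one | CC1=CC=C2C(C)(C)CCC[C@]2(C)C1=O
F8 | step 1 | lithium (4aS,8aS)-2,5,5,8a-tetramethyl-4a,5,6,7,8,8a-hexahydronaphthalen-1-olate | [Li+].[O-]C1=C(C)C=C[C@H]2C(C)(C)CCC[C@]12C
F9 | step 1 | (4aS,8aS)-2,5,5,8a-tetramethyl-4a,5,6,7,8,8a-hexahydronaphthalen-1(2H)-one (C2 epimers) | CC1C=C[C@H]2C(C)(C)CCC[C@]2(C)C1=O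
F10 | step 2 | (4aR,8aS)-4-hydroxy-2,5,5,8a-tetramethyl-4a,5,8,8a-tetrahydronaphthalen-1(4H)-one (C4 epimers) | CC1=CC(O)[C@@H]2C(C)(C)C=CC[C@]2(C)C1=O
F11 | step 4 | (4aS,8aS)-2,5,5,8a-tetramethyloctahydronaphthalen-1(2H)-one (C2 epimers) | CC1CC[C@H]2C(C)(C)CCC[C@]2(C)C1=O
F12 | step 4 | lithium (4aS,8aS)-2,5,5,8a-tetramethyl-3,4,4a,5,6,7,8,8a-octahydronaphthalen-1-olate | [Li+].[O-]C1=C(C)CC[C@H]2C(C)(C)CCC[C@]12C
F13 | step 4 | trimethyl{[(4aS,8aS)-2,5,5,8a-tetramethyl-3,4,4a,5,6,7,8,8a-octahydronaphthalen-1-yl]oxy}silane | C[Si](C)(C)OC1=C(C)CC[C@H]2C(C)(C)CCC[C@]12C
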